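**Plan**

- Retrosynthesis: the C8 ester C–O bond is cut first, then the two exocyclic methylenes (C11=C13 from a C12 aldehyde, C4=C3 from a C4 ketone). The ring bonds C9–C8 and C6–C7 are cut next, removing C7–C8 as a siloxyalkyne and leaving a cyclobutanone (C6, C5, C10, C9) whose C6–C9 bond is not in the target. C10–vinyl and C10–CH3 are cut last, back to a cyclobutenone from a ketene and ethoxyacetylene.
- Forward: the four-membered ring is made first, then CH3 and vinyl are placed on C10, then the six-membered ring arises by two-carbon ring expansion, followed by reductions, acylation and side-chain adjustment.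
- Enabling feature: the quaternary C10 (CH3, vinyl) sits between CH2-9 and C5, and the carbinol carbon C6 is 1,4 to C9. C6/C5/C10/C9 therefore map onto a strained cyclobutanone whose acyl–CH2 bond can take up a two-carbon alkyne unit.
- Stereochemistry: C5 comes from the (S)-malate acetonide (diastereomer separation; that auxiliary centre is erased in step 16). C10 is set by vinyl addition anti to the C5 group. C6, C7 and C8 are set by hydride and proton delivery to the face opposite the C10 methyl and the C5 group. The Z-enoate geometry is inherited from a butenolide.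
- Numbering used below (elemane style): C10 = quaternary ring carbon; C9 = ring CH2; C8 = ester carbinol; C7 carries C11(=C13)C12; C6 = free carbinol; C5 carries C4(=C3)C15.

Key step: step 7

Assumption: the facial selectivity of the ketene cycloaddition in step 2 is taken as modest and is not relied on; the two C5 epimers are diastereomers and the required one is isolated by chromatography.

Abbreviations: PMB = 4-methoxybenzyl, TIPS = triisopropylsilyl, TBS = tert-butyldimethylsilyl.

**Step 1**
Reactants: 1 methyl [(4S)-2,2-dimethyl-1,3-dioxolan-4-yl]acetate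
Product: 2 [(4S)-2,2-dimethyl-1,3-dioxolan-4-yl]acetic acid
Conditions: LiOH, THF/H2O, 0 °C; then cold 1 M HCl to pH 4
Reagents that add atoms: lithium hydroxide, [Li+].[OH-]
Why: Ester saponification; the acetonide should survive the brief, cold, weakly acidic work-up and the stereocenter is not touched.

**Step 2**
Reactants: 2 [(4S)-2,2-dimethyl-1,3-dioxolan-4-yl]acetic acid; 3 ethoxyethyne
Product: 6 (4R)-4-[(4S)-2,2-dimethyl-1,3-dioxolan-4-yl]-3-ethoxycyclobut-2-en-1-one, via acyl chloride 4 (not isolated), via ketene 5 (not isolated)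
Conditions: 1-chloro-N,N,2-trimethylprop-1-en-1-amine, CH2Cl2, 0 °C; then slow addition to 3 (excess), Et3N, Et2O, 0 °C → rt; chromatography
Reagents that add atoms: none
Why: Dehydrochlorination gives the alkylketene, which should undergo the regioselective ketene–ynol ether [2+2] cycloaddition (nucleophilic CH terminus of 3 to the ketene carbonyl carbon); the new ring stereocenter (later C5) forms next to the dioxolane center, and the required (4R) diastereomer is separated from its epimer.

**Step 3**
Reactants: 6 (4R)-4-[(4S)-2,2-dimethyl-1,3-dioxolan-4-yl]-3-ethoxycyclobut-2-en-1-one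
Product: 8 (4R)-4-[(4S)-2,2-dimethyl-1,3-dioxolan-4-yl]-3-methylcyclobut-2-en-1-one, via carbinol 7 (not isolated)
Conditions: MeLi, THF, −78 °C; then 0.5 M HCl, 0 °C
Reagents that add atoms: methyllithium, [Li]C
Why: 1,2-Addition to the vinylogous ester followed by acid-induced loss of ethanol (Stork–Danheiser-type 1,3-carbonyl transposition) puts CH3 on the future C10 and the carbonyl on the future C6; the ring stereocenter is not enolized because the enolate would be a cyclobutadiene-type anion.

**Step 4**
Reactants: 8 (4R)-4-[(4S)-2,2-dimethyl-1,3-dioxolan-4-yl]-3-methylcyclobut-2-en-1-one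
Product: 9 (2R,3S)-2-[(4S)-2,2-dimethyl-1,3-dioxolan-4-yl]-3-ethenyl-3-methylcyclobutan-1-one
Conditions: CH2=CHMgBr, CuBr·SMe2 (10 mol%), THF, −78 °C; then sat. aq. NH4Cl
Reagents that add atoms: vinylmagnesium bromide, C=C[Mg]Br
Why: Copper-catalyzed conjugate addition to the strained enone; vinyl should enter anti to the branched dioxolanyl group on the neighbouring carbon, which sets the quaternary C10 with CH3 cis to the C5 substituent.

**Step 5**
Reactants: 10 but-3-yn-1-ol
Product: 11 1-[(but-3-yn-1-yloxy)methyl]-4-methoxybenzene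
Conditions: NaH, PMBCl, Bu4NI (cat.), THF/DMF, 0 °C → rt
Reagents that add atoms: 4-methoxybenzyl chloride, COc1ccc(CCl)cc1
Why: Williamson etherification of the alkoxide, which forms in preference to the acetylide.

**Step 6**
Reactants: 11 1-[(but-3-yn-1-yloxy)methyl]-4-methoxybenzene
Product: 14 triisopropyl({4-[(4-methoxybenzyl)oxy]but-1-yn-1-yl}oxy)silane, via lithium acetylide 12 (not isolated), via lithium ynolate 13 (not isolated)
Conditions: n-BuLi, THF, −78 °C; LiOOt-Bu (from t-BuOOH and LiHMDS), −78 → 0 °C; TIPSOTf, −78 °C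
Reagents that add atoms: tert-butyl hydroperoxide, CC(C)(C)OO; triisopropylsilyl trifluoromethanesulfonate, CC(C)[Si](OS(=O)(=O)C(F)(F)F)(C(C)C)C(C)C
Why: Known oxidation of a lithium acetylide to the ynolate by lithium tert-butyl peroxide, followed by O-silylation with the bulky silyl triflate, gives an isolable siloxyalkyne.

**Step 7**
Reactants: 9 (2R,3S)-2-[(4S)-2,2-dimethyl-1,3-dioxolan-4-yl]-3-ethenyl-3-methylcyclobutan-1-one; 14 triisopropyl({4-[(4-methoxybenzyl)oxy]but-1-yn-1-yl}oxy)silane
Product: 15 (5S,6R)-6-[(4S)-2,2-dimethyl-1,3-dioxolan-4-yl]-5-ethenyl-2-{2-[(4-methoxybenzyl)oxy]ethyl}-5-methyl-3-[(triisopropylsilyl)oxy]cyclohex-2-en-1-one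
Conditions: Ni(cod)2 (10 mol%), PCy3 (20 mol%), toluene, 70 °C
Reagents that add atoms: none
Why: Proposed new method: zerovalent nickel should couple the C6 carbonyl of 9 with the alkyne by oxidative cyclization (the alkyne carbon remote from oxygen bonds to the carbonyl carbon and forms C6–C7), the spiro oxanickelacyclopentene should then release ring strain by β-carbon elimination of the C6–C9 bond, and C(sp3)–C(sp2) reductive elimination from the seven-membered nickelacycle should form C9–C8 and return the catalyst. The closest known reaction type is the nickel-catalyzed intermolecular insertion of dialkyl- and aryl-substituted alkynes into 3-substituted cyclobutanones to give cyclohex-2-enones; a heteroatom-substituted alkyne and a 2-substituted cyclobutanone have not been shown. The six-membered ring is closed by that reductive elimination, so the step is a formal [4+2] ring expansion in which the C6–C9 bond, absent from the target, is traded for the two new ring bonds. No stereocenter is created, and C5 and C10 should pass through unchanged because the medium is neutral and C5 is not enolized. The step needs cleavage of C6–C9 and not C6–C5, which the branched, saturated dioxolanyl group on C5 should secure (a secondary alkylnickel next to a quaternary carbon is disfavoured and no allyl or enolate stabilization is available on that side). It also needs the oxygen-bearing alkyne carbon to end at C8, which the polarization of the ynol ether should secure.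

**Step 8**
Reactants: 15 (5S,6R)-6-[(4S)-2,2-dimethyl-1,3-dioxolan-4-yl]-5-ethenyl-2-{2-[(4-methoxybenzyl)oxy]ethyl}-5-methyl-3-[(triisopropylsilyl)oxy]cyclohex-2-en-1-one
Product: 16 the C6 allylic alcohol of 15 (6-OH cis to the C10 methyl and the C5 dioxolanyl group; silyl enol ether retained)
Conditions: DIBAL-H, CH2Cl2, −78 °C; aq. Rochelle salt
Reagents that add atoms: none
Why: 1,2-Reduction of the vinylogous silyl ester carbonyl; hydride should be delivered to the face opposite the C5 dioxolanyl group and the C10 methyl, which lie on the same side, so the new C6 hydroxyl ends cis to both.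

**Step 9**
Reactants: 16 the C6 allylic alcohol of 15
Product: 17 β-hydroxy ketone (C8 ketone; 6-OH, C7 side chain, C5 dioxolanyl and C10 methyl all cis)
Conditions: TBAF, AcOH, THF, −40 → 0 °C
Reagents that add atoms: none
Why: Buffered fluoride cleavage of the silyl enol ether unveils the C8 ketone without acid, so Stork–Danheiser-type loss of the C6 oxygen and retro-aldol cleavage are avoided; C7 should be protonated from the face opposite the C6 hydroxyl, giving the equatorial side chain, which is also the thermodynamic epimer.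

**Step 10**
Reactants: 17 β-hydroxy ketone
Product: 18 all-cis 4-[(4S)-2,2-dimethyl-1,3-dioxolan-4-yl]-5-ethenyl-2-{2-[(4-methoxybenzyl)oxy]ethyl}-5-methylcyclohexane-1,3-diol (1-OH = C8, 3-OH = C6; both hydroxyls, the C7 chain, the C5 group and the C10 methyl on one face)
Conditions: LiBH(s-Bu)3, THF, −78 °C; then H2O
Reagents that add atoms: none
Why: Bulky-hydride ketone reduction; with the C5 and C7 substituents equatorial, the axial C10 methyl and axial C6 oxygen block axial attack, so hydride should enter equatorially and give the axial C8 alcohol cis to the C6 hydroxyl.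

**Step 11**
Reactants: 19 3-methylfuran-2(5H)-one
Product: 23 (2Z)-4-(acetyloxy)-2-methylbut-2-enoic acid, via potassium hydroxy carboxylate 20 (not isolated), via silyl ester 21 (not isolated), via acetoxy silyl ester 22 (not isolated)
Conditions: KOH (1 equiv), MeOH/H2O, rt, evaporate; TBSCl (1 equiv), DMF, 0 °C; Ac2O, pyridine, DMAP (cat.), 0 °C; aq. NaHCO3, then pH 3
Reagents that add atoms: potassium hydroxide, [K+].[OH-]; acetic anhydride, CC(=O)OC(C)=O
Why: Saponification opens the butenolide with the Z geometry fixed by the ring; transient silylation of the carboxylate should prevent relactonization through a mixed anhydride while the hydroxyl is acetylated, and the silyl ester is hydrolyzed on work-up.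

**Step 12**
Reactants: 18 all-cis cyclohexane-1,3-diol; 23 (2Z)-4-(acetyloxy)-2-methylbut-2-enoic acid
Product: 25 the C8 mono-ester of 18 with acid 23 (6-OH free), via mixed anhydride 24 (not isolated)
Conditions: 23, 2,4,6-trichlorobenzoyl chloride, Et3N, toluene, rt; then 18, DMAP, 40 °C
Reagents that add atoms: none
Why: Yamaguchi esterification, a method used for angelate-type acids because it limits Z to E isomerization; the C8 hydroxyl (next to CH2-9) should react in preference to the C6 hydroxyl, which is flanked by the branched C5 substituent.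

**Step 13**
Reactants: 25 the C8 mono-ester of 18
Product: 26 the C6 tert-butyldimethylsilyl ether of 25
Conditions: TBSOTf, 2,6-lutidine, CH2Cl2, 0 °C → rt
Reagents that add atoms: tert-butyldimethylsilyl trifluoromethanesulfonate, CC(C)(C)[Si](C)(C)OS(=O)(=O)C(F)(F)F
Why: Silylation of the hindered axial secondary alcohol with the silyl triflate; the group shields C6 during the two later oxidations.

**Step 14**
Reactants: 26 the C6 silyl ether
Product: 27 the (S)-1,2-diol at C4/C15 (acetonide removed)
Conditions: AcOH/H2O (4:1), 35 °C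
Reagents that add atoms: none
Why: Mild acid hydrolysis of a terminal isopropylidene acetal; the hindered secondary silyl ether, the PMB ether and the esters should survive.

**Step 15**
Reactants: 27 the C4/C15 diol
Product: 28 the C15 primary tert-butyldimethylsilyl ether (C4 secondary OH free)
Conditions: TBSCl, imidazole, CH2Cl2, 0 °C
Reagents that add atoms: tert-butyldimethylsilyl chloride, CC(C)(C)[Si](C)(C)Cl
Why: Selective silylation of the primary hydroxyl of a 1,2-diol on steric grounds.

**Step 16**
Reactants: 28 the C15 silyl ether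
Product: 29 the C4 ketone (α-silyloxy ketone)
Conditions: Dess–Martin periodinane, NaHCO3, CH2Cl2, rt
Reagents that add atoms: none
Why: Buffered, non-basic oxidation of the only free hydroxyl; the auxiliary stereocenter at C4 is erased here, and C5 should not epimerize under these conditions.

**Step 17**
Reactants: 29 the C4 ketone
Product: 30 the C4=C3 methylene compound (2-(silyloxymethyl)vinyl group on C5)
Conditions: Zn, CH2Br2, TiCl4, THF/CH2Cl2, 0 °C → rt
Reagents that add atoms: dibromomethane, BrCBr
Why: Lombardo–Takai methylenation, which is non-basic (no epimerization at C5 and no β-elimination of the C6 silyloxy group) and selective for ketones over esters.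

**Step 18**
Reactants: 30 the methylene compound
Product: 31 the C12 primary alcohol (PMB removed)
Conditions: DDQ, CH2Cl2/pH 7 buffer, 0 °C
Reagents that add atoms: none
Why: Oxidative cleavage of the PMB ether, orthogonal to the silyl ethers, the esters and the unactivated alkenes.

**Step 19**
Reactants: 31 the C12 alcohol
Product: 32 the C12 aldehyde
Conditions: Dess–Martin periodinane, NaHCO3, CH2Cl2, 0 °C → rt
Reagents that add atoms: none
Why: Mild oxidation of the primary alcohol; the C6 silyl ether prevents lactol formation.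

**Step 20**
Reactants: 32 the C12 aldehyde
Product: 34 the α-methylene aldehyde (C11=C13 in place), via Mannich base 33 (not isolated)
Conditions: CH2=NMe2+ I−, Et3N, CH2Cl2, rt
Reagents that add atoms: N,N-dimethylmethyleneiminium iodide, C=[N+](C)C.[I-]
Why: Mannich reaction with Eschenmoser's salt followed by elimination of dimethylamine is the standard α-methylenation of aldehydes and does not touch C7.

**Step 21**
Reactants: 34 the α-methylene aldehyde
Product: 35 the acrylic acid (C6 and C15 still silylated)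
Conditions: NaClO2, NaH2PO4, 2-methylbut-2-ene, t-BuOH/H2O, 0 °C
Reagents that add atoms: sodium chlorite, [Na+].[O-]Cl=O
Why: Pinnick oxidation converts enals to acids without alkene isomerization; the scavenger removes hypochlorous acid and protects the other alkenes.

**Step 22**
Reactants: 35 the bis-silyl acrylic acid
Product: 36 2-[(1S,2S,3R,4S,6R)-6-{[(2Z)-4-(acetyloxy)-2-methylbut-2-enoyl]oxy}-4-ethenyl-2-hydroxy-3-(3-hydroxyprop-1-en-2-yl)-4-methylcyclohexyl]prop-2-enoic acid (target)
Conditions: HF·pyridine, pyridine, THF, 0 °C → rt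
Reagents that add atoms: none
Why: Buffered fluoride desilylation removes both silyl ethers without base, so acyl migration from O8 to O6 is avoided, and the cold, short exposure should limit lactonization of the freed 6-hydroxyl onto the acid.

**Compound list**

1 | methyl [(4S)-2,2-dimethyl-1,3-dioxolan-4-yl]acetate | COC(=O)C[C@H]1COC(C)(C)O1 | starting material
2 | [(4S)-2,2-dimethyl-1,3-dioxolan-4-yl]acetic acid | OC(=O)C[C@H]1COC(C)(C)O1 | intermediate
3 | ethoxyethyne | C#COCC | starting material
4 | [(4S)-2,2-dimethyl-1,3-dioxolan-4-yl]acetyl chloride | ClC(=O)C[C@H]1COC(C)(C)O1 | intermediate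
5 | [(4S)-2,2-dimethyl-1,3-dioxolan-4-yl]ketene | O=C=C[C@H]1COC(C)(C)O1 | intermediate
6 | (4R)-4-[(4S)-2,2-dimethyl-1,3-dioxolan-4-yl]-3-ethoxycyclobut-2-en-1-one | O=C1C=C(OCC)[C@H]1[C@H]2COC(C)(C)O2 | intermediate
7 | (4S)-4-[(4S)-2,2-dimethyl-1,3-dioxolan-4-yl]-3-ethoxy-1-methylcyclobut-2-en-1-ol (carbinol epimers) | CC1(O)C=C(OCC)[C@H]1[C@H]2COC(C)(C)O2 | intermediate
8 | (4R)-4-[(4S)-2,2-dimethyl-1,3-dioxolan-4-yl]-3-methylcyclobut-2-en-1-one | CC1=CC(=O)[C@H]1[C@H]2COC(C)(C)O2 | intermediate
9 | (2R,3S)-2-[(4S)-2,2-dimethyl-1,3-dioxolan-4-yl]-3-ethenyl-3-methylcyclobutan-1-one | C=C[C@]1(C)CC(=O)[C@H]1[C@H]2COC(C)(C)O2 | intermediate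
10 | but-3-yn-1-ol | C#CCCO | starting material
11 | 1-[(but-3-yn-1-yloxy)methyl]-4-methoxybenzene | C#CCCOCc1ccc(OC)cc1 | intermediate
12 | lithium acetylide of 11 | [Li]C#CCCOCc1ccc(OC)cc1 | intermediate
13 | lithium 4-[(4-methoxybenzyl)oxy]but-1-yn-1-olate | [Li]OC#CCCOCc1ccc(OC)cc1 | intermediate
14 | triisopropyl({4-[(4-methoxybenzyl)oxy]but-1-yn-1-yl}oxy)silane | CC(C)[Si](OC#CCCOCc1ccc(OC)cc1)(C(C)C)C(C)C | intermediate
15 | (5S,6R)-6-[(4S)-2,2-dimethyl-1,3-dioxolan-4-yl]-5-ethenyl-2-{2-[(4-methoxybenzyl)oxy]ethyl}-5-methyl-3-[(triisopropylsilyl)oxy]cyclohex-2-en-1-one | C=C[C@]1(C)CC(O[Si](C(C)C)(C(C)C)C(C)C)=C(CCOCc2ccc(OC)cc2)C(=O)[C@H]1[C@H]3COC(C)(C)O3 | intermediate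
16 | C6 allylic alcohol of 15 (6-OH cis to C10 methyl and C5 dioxolanyl) | C=C[C@]1(C)CC(O[Si](C(C)C)(C(C)C)C(C)C)=C(CCOCc2ccc(OC)cc2)[C@@H](O)[C@H]1[C@H]3COC(C)(C)O3 | intermediate
17 | 4-[(4S)-2,2-dimethyl-1,3-dioxolan-4-yl]-5-ethenyl-3-hydroxy-2-{2-[(4-methoxybenzyl)oxy]ethyl}-5-methylcyclohexan-1-one (2-chain, 3-OH, 4-dioxolanyl and 5-CH3 all cis) | C=C[C@]1(C)CC(=O)[C@@H](CCOCc2ccc(OC)cc2)[C@@H](O)[C@H]1[C@H]3COC(C)(C)O3 | intermediate
18 | all-cis 4-[(4S)-2,2-dimethyl-1,3-dioxolan-4-yl]-5-ethenyl-2-{2-[(4-methoxybenzyl)oxy]ethyl}-5-methylcyclohexane-1,3-diol | C=C[C@]1(C)C[C@@H](O)[C@@H](CCOCc2ccc(OC)cc2)[C@@H](O)[C@H]1[C@H]3COC(C)(C)O3 | intermediate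
19 | 3-methylfuran-2(5H)-one | CC1=CCOC1=O | starting material
20 | potassium (2Z)-4-hydroxy-2-methylbut-2-enoate | [K+].[O-]C(=O)/C(C)=C\CO | intermediate
21 | tert-butyldimethylsilyl (2Z)-4-hydroxy-2-methylbut-2-enoate | CC(C)(C)[Si](C)(C)OC(=O)/C(C)=C\CO | intermediate
22 | tert-butyldimethylsilyl (2Z)-4-(acetyloxy)-2-methylbut-2-enoate | CC(C)(C)[Si](C)(C)OC(=O)/C(C)=C\COC(C)=O | intermediate
23 | (2Z)-4-(acetyloxy)-2-methylbut-2-enoic acid | OC(=O)/C(C)=C\COC(C)=O | intermediate
24 | (2Z)-4-(acetyloxy)-2-methylbut-2-enoic 2,4,6-trichlorobenzoic anhydride | O=C(OC(=O)/C(C)=C\COC(C)=O)c1c(Cl)cc(Cl)cc1Cl | intermediate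
25 | C8 (2Z)-4-(acetyloxy)-2-methylbut-2-enoate of 18 (6-OH free) | C=C[C@]1(C)C[C@@H](OC(=O)/C(C)=C\COC(C)=O)[C@@H](CCOCc2ccc(OC)cc2)[C@@H](O)[C@H]1[C@H]3COC(C)(C)O3 | intermediate
26 | C6 tert-butyldimethylsilyl ether of 25 | C=C[C@]1(C)C[C@@H](OC(=O)/C(C)=C\COC(C)=O)[C@@H](CCOCc2ccc(OC)cc2)[C@@H](O[Si](C)(C)C(C)(C)C)[C@H]1[C@H]3COC(C)(C)O3 | intermediate
27 | C4/C15 (S)-1,2-diol from 26 | C=C[C@]1(C)C[C@@H](OC(=O)/C(C)=C\COC(C)=O)[C@@H](CCOCc2ccc(OC)cc2)[C@@H](O[Si](C)(C)C(C)(C)C)[C@H]1[C@H](O)CO | intermediate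
28 | C15 tert-butyldimethylsilyl ether of 27 (C4-OH free) | C=C[C@]1(C)C[C@@H](OC(=O)/C(C)=C\COC(C)=O)[C@@H](CCOCc2ccc(OC)cc2)[C@@H](O[Si](C)(C)C(C)(C)C)[C@H]1[C@H](O)CO[Si](C)(C)C(C)(C)C | intermediate
29 | C4 ketone from 28 | C=C[C@]1(C)C[C@@H](OC(=O)/C(C)=C\COC(C)=O)[C@@H](CCOCc2ccc(OC)cc2)[C@@H](O[Si](C)(C)C(C)(C)C)[C@H]1C(=O)CO[Si](C)(C)C(C)(C)C | intermediate
30 | C4=C3 methylene compound from 29 | C=C[C@]1(C)C[C@@H](OC(=O)/C(C)=C\COC(C)=O)[C@@H](CCOCc2ccc(OC)cc2)[C@@H](O[Si](C)(C)C(C)(C)C)[C@H]1C(=C)CO[Si](C)(C)C(C)(C)C | intermediate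
31 | C12 primary alcohol from 30 | C=C[C@]1(C)C[C@@H](OC(=O)/C(C)=C\COC(C)=O)[C@@H](CCO)[C@@H](O[Si](C)(C)C(C)(C)C)[C@H]1C(=C)CO[Si](C)(C)C(C)(C)C | intermediate
32 | C12 aldehyde from 31 | C=C[C@]1(C)C[C@@H](OC(=O)/C(C)=C\COC(C)=O)[C@@H](CC=O)[C@@H](O[Si](C)(C)C(C)(C)C)[C@H]1C(=C)CO[Si](C)(C)C(C)(C)C | intermediate
33 | C11 dimethylaminomethyl aldehyde (Mannich base, C11 epimers) | C=C[C@]1(C)C[C@@H](OC(=O)/C(C)=C\COC(C)=O)[C@@H](C(CN(C)C)C=O)[C@@H](O[Si](C)(C)C(C)(C)C)[C@H]1C(=C)CO[Si](C)(C)C(C)(C)C | intermediate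
34 | α-methylene aldehyde from 32 | C=C[C@]1(C)C[C@@H](OC(=O)/C(C)=C\COC(C)=O)[C@@H](C(=C)C=O)[C@@H](O[Si](C)(C)C(C)(C)C)[C@H]1C(=C)CO[Si](C)(C)C(C)(C)C | intermediate
35 | 6,15-bis-O-tert-butyldimethylsilyl ether of the target acid | C=C[C@]1(C)C[C@@H](OC(=O)/C(C)=C\COC(C)=O)[C@@H](C(=C)C(=O)O)[C@@H](O[Si](C)(C)C(C)(C)C)[C@H]1C(=C)CO[Si](C)(C)C(C)(C)C | intermediate
36 | 2-[(1S,2S,3R,4S,6R)-6-{[(2Z)-4-(acetyloxy)-2-methylbut-2-enoyl]oxy}-4-ethenyl-2-hydroxy-3-(3-hydroxyprop-1-en-2-yl)-4-methylcyclohexyl]prop-2-enoic acid | C=C[C@]1(C)C[C@@H](OC(=O)/C(C)=C\COC(C)=O)[C@@H](C(=C)C(=O)O)[C@@H](O)[C@H]1C(=C)CO | target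

**Count and risks**

Total step count: 22. Longest linear sequence: 19 steps (steps 1–4, 7–10, 12–22); steps 5–6 and step 11 are side branches.

Steps most likely to fail:

1. Step 7 (Proposed new method). The insertion may stall with the α-branched cyclobutanone, the alkyne may oligomerize faster than it inserts, or the wrong acyl–carbon bond may be cleaved. Fallback by known chemistry, setting out from 9 and returning at 15: kinetic deprotonation of 9 at the CH2 group (LDA, THF, −78 °C) and C-acylation with 1-{4-[(4-methoxybenzyl)oxy]butanoyl}-1H-benzotriazole should give the 2-acylcyclobutanone F1. Strain-driven retro-Claisen opening with NaOMe in MeOH should give the δ-keto ester F2. Dieckmann-type closure with KOt-Bu in THF should give the cyclohexane-1,3-dione F3, and O-silylation at the less hindered C8 oxygen (TIPSOTf, Et3N, CH2Cl2, −78 °C) returns 15. In this fallback the two ring bonds are made in separate operations.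

2. Step 2. Facial selectivity at the new ring stereocenter may be poor, and the alkylketene may dimerize or lose the neighbouring acetonide oxygen by β-elimination before it is trapped. Fallback, setting out from 2 and returning at 8: coupling of 2 with (2R,5R)-2,5-dimethylpyrrolidine gives the amide F4. Activation with triflic anhydride and 2,6-di-tert-butyl-4-methylpyridine forms a chiral keteniminium ion that is trapped by propyne in a [2+2] cycloaddition to give the cyclobuteniminium triflate F5. Aqueous hydrolysis releases the auxiliary and gives 8 directly, with the auxiliary controlling the face (the auxiliary enantiomer is chosen to match the required C5 configuration).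

3. Step 12. Acylation of the axial hydroxyl may be incomplete, the activated acid may isomerize from Z to E, or the acyl group may end on the wrong hydroxyl. Fallback, setting out from 18 and returning at 26: esterification of the C8 hydroxyl with 2-[bis(2,2,2-trifluoroethoxy)phosphoryl]propanoic acid (DCC, DMAP) gives the phosphonopropionate F6. Silylation of the C6 hydroxyl (TBSOTf, 2,6-lutidine) gives F7. Still–Gennari olefination of F7 with 2-oxoethyl acetate (KHMDS, 18-crown-6, THF, −78 °C) builds the Z-enoate on the substrate and gives 26.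

**Further compounds**

F1 | step 7 | 2-{4-[(4-methoxybenzyl)oxy]butanoyl} derivative of 9 (acylated at the ring CH2; enolizable center unspecified) | C=C[C@]1(C)C(C(=O)CCCOCc2ccc(OC)cc2)C(=O)[C@H]1[C@H]3COC(C)(C)O3
F2 | step 7 | methyl (2R,3S)-2-[(4S)-2,2-dimethyl-1,3-dioxolan-4-yl]-3-ethenyl-8-[(4-methoxybenzyl)oxy]-3-methyl-5-oxooctanoate | C=C[C@](C)(CC(=O)CCCOCc1ccc(OC)cc1)[C@@H](C(=O)OC)[C@H]2COC(C)(C)O2
F3 | step 7 | 4-[(4S)-2,2-dimethyl-1,3-dioxolan-4-yl]-5-ethenyl-2-{2-[(4-methoxybenzyl)oxy]ethyl}-5-methylcyclohexane-1,3-dione (4-dioxolanyl cis to 5-CH3; C2 enolizable) | C=C[C@]1(C)CC(=O)C(CCOCc2ccc(OC)cc2)C(=O)[C@H]1[C@H]3COC(C)(C)O3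
F4 | step 2 | 1-[(2R,5R)-2,5-dimethylpyrrolidin-1-yl]-2-[(4S)-2,2-dimethyl-1,3-dioxolan-4-yl]ethan-1-one | C[C@@H]1CC[C@@H](C)N1C(=O)C[C@H]2COC(C)(C)O2
F5 | step 2 | cyclobuteniminium triflate (iminium form of 8 with the (2R,5R)-2,5-dimethylpyrrolidine auxiliary) | C[C@@H]1CC[C@@H](C)[N+]1=C2C=C(C)[C@@H]2[C@H]3COC(C)(C)O3.[O-]S(=O)(=O)C(F)(F)F
F6 | step 12 | C8 2-[bis(2,2,2-trifluoroethoxy)phosphoryl]propanoate of 18 (6-OH free) | C=C[C@]1(C)C[C@@H](OC(=O)C(C)P(=O)(OCC(F)(F)F)OCC(F)(F)F)[C@@H](CCOCc2ccc(OC)cc2)[C@@H](O)[C@H]1[C@H]3COC(C)(C)O3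
F7 | step 12 | C6 tert-butyldimethylsilyl ether of F6 | C=C[C@]1(C)C[C@@H](OC(=O)C(C)P(=O)(OCC(F)(F)F)OCC(F)(F)F)[C@@H](CCOCc2ccc(OC)cc2)[C@@H](O[Si](C)(C)C(C)(C)C)[C@H]1[C@H]3COC(C)(C)O3
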